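**Overview**

- Cuts: the pyran O–CMe2 bond is cut first (retro oxa-6π to an o-quinone methide, a tautomer of a 3-prenyl-o-quinone). Ring B is then taken back to a 6-hydroxycyclohex-2-enone, which is cut at C5–O, C2–prenyl, C1–chain and C3–prenyl down to cyclohexane-1,3-dione; the chain is cut from ring A at the olefination bond.
- Forward: ring A is bought as an aldehyde and extended to a 3-arylpropyl iodide. The carbocycle of ring B is bought as the dione and substituted by carbonyl chemistry in the order C3 prenyl, C1 chain (which joins the halves), C2 prenyl, C5 oxygen.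
- Ring B becomes aromatic and the pyran closes in a single flask (oxidation, then base); desilylation ends the route.
- Enabling feature: with C4 and C5 at the quinone level, the C3 prenyl group ortho to the C4 oxygen makes ring B a tautomer of the 1-oxatriene O=C4–C3=CH–CH=CMe2. The 2,2-dimethyl-2H-pyran ring (O, CMe2, CH=CH, C3, C4) is its electrocyclic isomer.
- Stereochemistry: the target has no stereocentre. The sp3 centres of the cyclohexenone intermediates are carried as racemates or mixtures and vanish on aromatisation; the only defined alkene (cis, in the pyran) is fixed by the ring.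

Key step: step 11

Remarks on the chemistry:
- Ring B is numbered C1 (arylpropyl chain), C2 (prenyl), C3 (carbon carrying the pyran CH=CH), C4 (pyran oxygen), C5 (OH), C6 (H).
- Ar = 2-methoxy-4-(triisopropylsilyloxy)phenyl; prenyl = 3-methylbut-2-en-1-yl.
- Dione 3 is drawn as its diketo tautomer, and prenylbarium chloride 14 is assumed to be the monomeric σ-allyl species.

**Route**

Step 1
Reactants: 1 cyclohexane-1,3-dione; 2 prenyl bromide (1-bromo-3-methylbut-2-ene)
Product: 3 2-prenylcyclohexane-1,3-dione
Conditions: KOH (1 equiv), H2O, 0 °C to rt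
Reagents that add atoms: none
Why: The fully formed dione enolate is alkylated by the soft allylic bromide mainly at its central carbon (C-alkylation of a cyclic 1,3-dione in aqueous base), which places the future C3 prenyl group.

Step 2
Reactants: 3 2-prenylcyclohexane-1,3-dione
Product: 4 3-methoxy-2-prenylcyclohex-2-en-1-one
Conditions: Me2SO4, K2CO3, acetone, reflux
Reagents that add atoms: dimethyl sulfate, COS(=O)(=O)OC
Why: O-Alkylation of the enolised 2-alkyl-1,3-dione by the hard electrophile dimethyl sulfate gives the vinylogous ester, and the absence of acid keeps the enol oxygen from adding to the prenyl alkene.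

Step 3
Reactants: 5 4-hydroxy-2-methoxybenzaldehyde
Product: 6 2-methoxy-4-(triisopropylsilyloxy)benzaldehyde
Conditions: i-Pr3SiCl, imidazole, DMF, rt
Reagents that add atoms: triisopropylsilyl chloride, CC(C)[Si](Cl)(C(C)C)C(C)C
Why: Standard silylation of a phenol (silyl chloride with imidazole); the triisopropylsilyl ether is chosen because it should withstand amide bases, allylic metal reagents, cold dilute acid and the later oxidant, yet falls to fluoride at the end.

Step 4
Reactants: 6 2-methoxy-4-(triisopropylsilyloxy)benzaldehyde; 7 triethyl phosphonoacetate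
Product: 8 ethyl (E)-3-Ar-prop-2-enoate
Conditions: NaH, THF, 0 °C to rt
Reagents that add atoms: none
Why: Horner–Wadsworth–Emmons olefination of an aromatic aldehyde with a stabilised phosphonate anion gives the (E)-cinnamate, whose geometry is irrelevant because the alkene is hydrogenated next.

Step 5
Reactants: 8 ethyl (E)-3-Ar-prop-2-enoate
Product: 9 ethyl 3-Ar-propanoate
Conditions: H2 (1 atm), 10% Pd/C, EtOAc, rt
Reagents that add atoms: none
Why: Catalytic hydrogenation of a conjugated alkene over palladium on carbon leaves the ester, the aryl methyl ether and the aryl silyl ether untouched.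

Step 6
Reactants: 9 ethyl 3-Ar-propanoate
Product: 10 3-Ar-propan-1-ol
Conditions: i-Bu2AlH (2.5 equiv), CH2Cl2, −78 to 0 °C; aqueous potassium sodium tartrate (KNaC4H4O6)
Reagents that add atoms: none
Why: Reduction of an ester to the primary alcohol by an aluminium hydride at low temperature, under which the aryl silyl ether should survive.

Step 7
Reactants: 10 3-Ar-propan-1-ol
Product: 11 3-Ar-propyl iodide (1-iodo-3-Ar-propane)
Conditions: I2, PPh3, imidazole, CH2Cl2, 0 °C to rt
Reagents that add atoms: iodine, II
Why: Appel-type iodination converts the primary alcohol into the iodide by SN2 displacement of the alkoxyphosphonium ion under essentially neutral conditions.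

Step 8
Reactants: 4 3-methoxy-2-prenylcyclohex-2-en-1-one; 11 3-Ar-propyl iodide
Product: 12 6-(3-Ar-propyl)-3-methoxy-2-prenylcyclohex-2-en-1-one (racemic)
Conditions: LiN(i-Pr)2, THF, −78 °C; DMPU; then 11, −78 to 0 °C
Reagents that add atoms: none
Why: A vinylogous ester is deprotonated kinetically at the α′ carbon and the lithium enolate, activated by DMPU, is alkylated by the primary iodide (Stork–Danheiser alkylation); the new stereocentre forms as a racemate and is destroyed later.

Step 9
Reactants: 12 6-(3-Ar-propyl)-3-methoxy-2-prenylcyclohex-2-en-1-one; 13 prenyl chloride (1-chloro-3-methylbut-2-ene)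
Product: 16 4-(3-Ar-propyl)-2,3-diprenylcyclohex-2-en-1-one (racemic), via prenylbarium chloride 14 (not isolated), via tertiary carbinol 15 (not isolated)
Conditions: BaI2, lithium biphenylide (LiC12H10, 2 equiv per BaI2), THF, rt (gives zerovalent barium); 13, −78 °C; 12, −78 °C; then 1 M HCl, THF, 0 °C
Reagents that add atoms: water, O
Why: Stork–Danheiser transposition in which the allylic barium reagent adds to the carbonyl through the carbon that carried chlorine (α-selective 1,2-addition, unlike the magnesium reagent) and cold dilute acid converts the 3-methoxy allylic carbinol into the transposed enone, placing the second prenyl group on C2 and the carbonyl on C4; the ring stereocentre stays racemic.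

Step 10
Reactants: 16 4-(3-Ar-propyl)-2,3-diprenylcyclohex-2-en-1-one
Product: 17 6-hydroxy-4-(3-Ar-propyl)-2,3-diprenylcyclohex-2-en-1-one (acyloin, mixture of diastereomers)
Conditions: KN(SiMe3)2, THF, −78 °C (enone added to the base); 3-phenyl-2-(phenylsulfonyl)oxaziridine, −78 °C; aqueous NH4Cl
Reagents that add atoms: 3-phenyl-2-(phenylsulfonyl)oxaziridine, O=S(=O)(c1ccccc1)N1OC1c1ccccc1
Why: A hindered amide base deprotonates the cyclohexenone kinetically at the α′ carbon and the cross-conjugated potassium enolate is oxidised at carbon by the N-sulfonyloxaziridine (Davis hydroxylation), which does not epoxidise the trisubstituted alkenes; the carbinol centre forms as a mixture, which is harmless because it is oxidised in the next step.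

Step 11
Reactants: 17 6-hydroxy-4-(3-Ar-propyl)-2,3-diprenylcyclohex-2-en-1-one
Product: 22 6-(3-Ar-propyl)-2,2-dimethyl-5-prenyl-2H-chromen-8-ol (Kazinol N triisopropylsilyl ether), via ene-1,2-dione 18 (not isolated), via catechol 19 (not isolated), via o-quinone 20 (not isolated), via o-quinone methide 21 (not isolated)
Conditions: 2-iodoxybenzoic acid (2.0 equiv, no excess), DMSO, rt, argon, dark; then Et3N (5 equiv), rt
Reagents that add atoms: none
Why: Proposed new method: the first equivalent of 2-iodoxybenzoic acid oxidises the acyloin to ene-1,2-dione 18, a keto tautomer of catechol 19 that aromatises by two enolisations, the second equivalent oxidises 19 to o-quinone 20, and Et3N then relays a proton from the doubly activated CH2 of the C3 prenyl group to the C5 oxygen through the extended enolate, giving o-quinone methide 21. The closest known reaction types are the oxidation of acyloins and of catechols by 2-iodoxybenzoic acid, the amine-induced isomerisation of prenylated p-benzoquinones to chromenols and the DDQ cyclodehydrogenation of o-prenylphenols; running them as one sequence on a 3-prenyl-o-quinone is the untested part. The pyran ring closes by a thermal disrotatory oxa-6π electrocyclisation of the 1-oxatriene O=C4–C3=CH–CH=CMe2 of 21, which forms the O–CMe2 bond, regenerates the aromatic sextet of ring B and is therefore fast and irreversible. No stereocentre is formed, and the new CH=CH bond is cis because it lies in the six-membered ring. The step needs the C3 prenyl group and the C4 oxygen to react rather than the C2 prenyl group, the C1 chain or the C5 oxygen, and the substrate provides for this because only the C3 methylene leads to a quinone methide with a carbonyl oxygen in reach of the CMe2 terminus, while the p-quinone methides from the other two methylenes have no ring closure open to them and can return to 20, as can the (E) isomer of 21. Oxidant must be spent before the base is added, since any excess would oxidise the free phenol of 22, hence no more than two equivalents are used.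

Step 12
Reactants: 22 Kazinol N triisopropylsilyl ether
Product: 23 Kazinol N, 6-[3-(4-hydroxy-2-methoxyphenyl)propyl]-2,2-dimethyl-5-prenyl-2H-chromen-8-ol
Conditions: Bu4NF, AcOH, THF, 0 °C
Reagents that add atoms: none
Why: Fluoride cleaves the aryl silyl ether through Si–F bond formation, and the acetic acid buffer keeps both phenols protonated so that the electron-rich chromenol is not exposed to base and air.

**Compound list**

1 | cyclohexane-1,3-dione | O=C1CCCC(=O)C1 | starting material
2 | prenyl bromide (1-bromo-3-methylbut-2-ene) | CC(C)=CCBr | starting material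
3 | 2-(3-methylbut-2-en-1-yl)cyclohexane-1,3-dione | CC(C)=CCC1C(=O)CCCC1=O | intermediate
4 | 3-methoxy-2-(3-methylbut-2-en-1-yl)cyclohex-2-en-1-one | COC1=C(CC=C(C)C)C(=O)CCC1 | intermediate
5 | 4-hydroxy-2-methoxybenzaldehyde | COc1cc(O)ccc1C=O | starting material
6 | 2-methoxy-4-(triisopropylsilyloxy)benzaldehyde | COc1cc(O[Si](C(C)C)(C(C)C)C(C)C)ccc1C=O | intermediate
7 | triethyl phosphonoacetate | CCOC(=O)CP(=O)(OCC)OCC | starting material
8 | ethyl (E)-3-[2-methoxy-4-(triisopropylsilyloxy)phenyl]prop-2-enoate | CCOC(=O)/C=C/c1ccc(O[Si](C(C)C)(C(C)C)C(C)C)cc1OC | intermediate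
9 | ethyl 3-[2-methoxy-4-(triisopropylsilyloxy)phenyl]propanoate | CCOC(=O)CCc1ccc(O[Si](C(C)C)(C(C)C)C(C)C)cc1OC | intermediate
10 | 3-[2-methoxy-4-(triisopropylsilyloxy)phenyl]propan-1-ol | OCCCc1ccc(O[Si](C(C)C)(C(C)C)C(C)C)cc1OC | intermediate
11 | 1-iodo-3-[2-methoxy-4-(triisopropylsilyloxy)phenyl]propane | COc1cc(O[Si](C(C)C)(C(C)C)C(C)C)ccc1CCCI | intermediate
12 | 3-methoxy-6-{3-[2-methoxy-4-(triisopropylsilyloxy)phenyl]propyl}-2-(3-methylbut-2-en-1-yl)cyclohex-2-en-1-one (racemic) | COc1cc(O[Si](C(C)C)(C(C)C)C(C)C)ccc1CCCC1CCC(OC)=C(CC=C(C)C)C1=O | intermediate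
13 | prenyl chloride (1-chloro-3-methylbut-2-ene) | CC(C)=CCCl | starting material
14 | prenylbarium chloride (not isolated) | CC(C)=CC[Ba]Cl | intermediate
15 | 3-methoxy-6-{3-[2-methoxy-4-(triisopropylsilyloxy)phenyl]propyl}-1,2-bis(3-methylbut-2-en-1-yl)cyclohex-2-en-1-ol (mixture of diastereomers, not isolated) | COc1cc(O[Si](C(C)C)(C(C)C)C(C)C)ccc1CCCC1CCC(OC)=C(CC=C(C)C)C1(O)CC=C(C)C | intermediate
16 | 4-{3-[2-methoxy-4-(triisopropylsilyloxy)phenyl]propyl}-2,3-bis(3-methylbut-2-en-1-yl)cyclohex-2-en-1-one (racemic) | COc1cc(O[Si](C(C)C)(C(C)C)C(C)C)ccc1CCCC1CCC(=O)C(CC=C(C)C)=C1CC=C(C)C | intermediate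
17 | 6-hydroxy-4-{3-[2-methoxy-4-(triisopropylsilyloxy)phenyl]propyl}-2,3-bis(3-methylbut-2-en-1-yl)cyclohex-2-en-1-one (mixture of diastereomers) | COc1cc(O[Si](C(C)C)(C(C)C)C(C)C)ccc1CCCC1CC(O)C(=O)C(CC=C(C)C)=C1CC=C(C)C | intermediate
18 | 5-{3-[2-methoxy-4-(triisopropylsilyloxy)phenyl]propyl}-3,4-bis(3-methylbut-2-en-1-yl)cyclohex-3-ene-1,2-dione (racemic, not isolated) | COc1cc(O[Si](C(C)C)(C(C)C)C(C)C)ccc1CCCC1CC(=O)C(=O)C(CC=C(C)C)=C1CC=C(C)C | intermediate
19 | 5-{3-[2-methoxy-4-(triisopropylsilyloxy)phenyl]propyl}-3,4-bis(3-methylbut-2-en-1-yl)benzene-1,2-diol (not isolated) | COc1cc(O[Si](C(C)C)(C(C)C)C(C)C)ccc1CCCc1cc(O)c(O)c(CC=C(C)C)c1CC=C(C)C | intermediate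
20 | 5-{3-[2-methoxy-4-(triisopropylsilyloxy)phenyl]propyl}-3,4-bis(3-methylbut-2-en-1-yl)cyclohexa-3,5-diene-1,2-dione (not isolated) | COc1cc(O[Si](C(C)C)(C(C)C)C(C)C)ccc1CCCC1=CC(=O)C(=O)C(CC=C(C)C)=C1CC=C(C)C | intermediate
21 | (6Z)-2-hydroxy-4-{3-[2-methoxy-4-(triisopropylsilyloxy)phenyl]propyl}-5-(3-methylbut-2-en-1-yl)-6-(3-methylbut-2-en-1-ylidene)cyclohexa-2,4-dien-1-one (CH=CMe2 cis to the C4 carbonyl, not isolated) | COc1cc(O[Si](C(C)C)(C(C)C)C(C)C)ccc1CCCC1=C(CC=C(C)C)/C(=C/C=C(C)C)C(=O)C(O)=C1 | intermediate
22 | 6-{3-[2-methoxy-4-(triisopropylsilyloxy)phenyl]propyl}-2,2-dimethyl-5-(3-methylbut-2-en-1-yl)-2H-chromen-8-ol (Kazinol N triisopropylsilyl ether) | COc1cc(O[Si](C(C)C)(C(C)C)C(C)C)ccc1CCCc1cc(O)c2c(c1CC=C(C)C)C=CC(C)(C)O2 | intermediate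
23 | Kazinol N, 6-[3-(4-hydroxy-2-methoxyphenyl)propyl]-2,2-dimethyl-5-(3-methylbut-2-en-1-yl)-2H-chromen-8-ol | COc1cc(O)ccc1CCCc1cc(O)c2c(c1CC=C(C)C)C=CC(C)(C)O2 | target

**Step count**

Total step count: 12.
Longest linear sequence: 10 steps (5 to 6, 8, 9, 10, 11, 12, 16, 17, 22 and 23; steps 3 to 12).

**Steps most likely to fail**

1. Step 11 (carries the new-method label).
What may go wrong: proton transfer from the C2 prenyl methylene or from the benzylic CH2 of the C1 chain, followed by irreversible rearomatisation to alkenyl catechols. Electron transfer or addition between the amine and the o-quinone is also possible, as is over-oxidation of the product phenol by oxidant left in the flask.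
Fallback (known reactions only): the fallback sets out from acyloin 17. Oxidation with 2-iodoxybenzoic acid in DMSO followed by a reductive work-up with aqueous Na2S2O4 should give catechol 19 as an isolated compound. Silylation with t-BuMe2SiCl (1 equiv) and imidazole at 0 °C should occur at the less hindered C5 hydroxyl, which is flanked by C6–H, whereas the C4 hydroxyl lies between the C3 prenyl group and the C5 oxygen. This gives the C5-O-silyl catechol monoether F1. DDQ in benzene at reflux, the established cyclodehydrogenation of o-prenylphenols, should then close the pyran onto the only free phenol and give the bis-silyl chromene F2. Bu4NF with AcOH removes both silyl groups, and the fallback rejoins the route at Kazinol N 23.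

2. Step 9.
What may go wrong: bond formation through the γ carbon of the allylic metal (allylic transposition to the 1,1-dimethylallyl carbinol), or enolisation of the hindered carbonyl in place of addition.
Fallback: the fallback sets out from vinylogous ester 12. Allylmagnesium bromide (C3H5MgBr, THF, −78 to 0 °C) is a symmetric allyl nucleophile that adds readily to hindered carbonyls. Followed by 1 M HCl at 0 °C it should give, through the tertiary allyl carbinol F3, the 3-allyl enone F4. Cross-metathesis of the terminal alkene with 2-methyl-2-butene (used as solvent) and the second-generation Grubbs catalyst (H2IMes)(PCy3)Cl2Ru=CHPh then converts the allyl into a prenyl group. The existing prenyl group is degenerate towards this exchange, and the large excess of 2-methyl-2-butene should suppress ring closure between the two side chains. The fallback rejoins the route at enone 16.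

3. Step 10.
What may go wrong: equilibration of the kinetic α′ enolate to the extended dienolate by proton transfer from the doubly allylic C3 prenyl methylene or from C4–H, leading to oxygenation at the wrong carbon. Addition of the enolate to the sulfonylimine by-product is a second possibility.
Fallback: the fallback sets out from enone 16. α′-Acetoxylation with Mn(OAc)3 in benzene at reflux is a known α′-selective oxidation of enones that does not pass through a free basic enolate, and should give the 6-acetoxy enone F5. Mild methanolysis (catalytic K2CO3, MeOH, 0 °C, argon) then releases the hydroxyl, and the fallback rejoins the route at acyloin 17.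

**Further compounds**

F1 | step 11 | 6-(tert-butyldimethylsilyloxy)-4-{3-[2-methoxy-4-(triisopropylsilyloxy)phenyl]propyl}-2,3-bis(3-methylbut-2-en-1-yl)phenol | COc1cc(O[Si](C(C)C)(C(C)C)C(C)C)ccc1CCCc1cc(O[Si](C)(C)C(C)(C)C)c(O)c(CC=C(C)C)c1CC=C(C)C
F2 | step 11 | 8-(tert-butyldimethylsilyloxy)-6-{3-[2-methoxy-4-(triisopropylsilyloxy)phenyl]propyl}-2,2-dimethyl-5-(3-methylbut-2-en-1-yl)-2H-chromene | COc1cc(O[Si](C(C)C)(C(C)C)C(C)C)ccc1CCCc1cc(O[Si](C)(C)C(C)(C)C)c2c(c1CC=C(C)C)C=CC(C)(C)O2
F3 | step 9 | 1-allyl-3-methoxy-6-{3-[2-methoxy-4-(triisopropylsilyloxy)phenyl]propyl}-2-(3-methylbut-2-en-1-yl)cyclohex-2-en-1-ol (mixture of diastereomers, not isolated) | COc1cc(O[Si](C(C)C)(C(C)C)C(C)C)ccc1CCCC1CCC(OC)=C(CC=C(C)C)C1(O)CC=C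
F4 | step 9 | 3-allyl-4-{3-[2-methoxy-4-(triisopropylsilyloxy)phenyl]propyl}-2-(3-methylbut-2-en-1-yl)cyclohex-2-en-1-one (racemic) | COc1cc(O[Si](C(C)C)(C(C)C)C(C)C)ccc1CCCC1CCC(=O)C(CC=C(C)C)=C1CC=C
F5 | step 10 | 6-acetoxy-4-{3-[2-methoxy-4-(triisopropylsilyloxy)phenyl]propyl}-2,3-bis(3-methylbut-2-en-1-yl)cyclohex-2-en-1-one (mixture of diastereomers) | COc1cc(O[Si](C(C)C)(C(C)C)C(C)C)ccc1CCCC1CC(OC(C)=O)C(=O)C(CC=C(C)C)=C1CC=C(C)C
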